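**Strategy.** The target is cut at the unsubstituted C7–C8 ethano bridge of the methylcyclohexene ring (hexahydronaphthalene numbering), which lies between the methyl-bearing olefinic C6 and the ring-fusion carbon C8a. Vinyltriphenylphosphonium bromide supplies both carbons tracelessly: in one operation an extended enolate adds through C8a to the vinyl group (C8–C8a) and the resulting ylide closes onto a methyl ketone (C6–C7, Wittig). The precursor is an achiral 4-(2-oxopropylidene)cyclohexenone from ketoisophorone. The cyclohexadiene formed is 1,4-hydrogenated to the cis-fused C5=C6 olefin, resolved by an ene-reductase, and joined as a vinyl triflate to a 1,2-dioxane alkyne built from (S)-2-methylglycidol.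

Key step: step 3

Remark: ring atoms are numbered as in 1,4,4a,7,8,8a-hexahydronaphthalene (C1 = CMe2, C2 = side-chain carbon); chain atoms carry primes (C1′ = CO2H … C8′). Compounds 2, 5 and 6 are racemates; 7 is a racemic cis compound whose SMILES shows the enantiomer carried forward. The ene-reductase of step 5 is assumed to be chosen from an Old Yellow Enzyme panel by screening.

Step 1
Reactants: 1 ketoisophorone (2,6,6-trimethylcyclohex-2-ene-1,4-dione)
Product: 2 rac-4-hydroxy-2,6,6-trimethyl-4-(prop-1-yn-1-yl)cyclohex-2-en-1-one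
Conditions: 1-propynylmagnesium bromide, THF, −78 → 0 °C; aq. NH4Cl
Reagents that add atoms: 1-propynylmagnesium bromide, CC#C[Mg]Br
Why: 1,2-addition of an alkynyl Grignard reagent should occur at the less hindered C4 carbonyl (C1 is flanked by CMe2 and C-Me); the carbinol stereocentre is racemic and is erased in step 2.

Step 2
Reactants: 2 rac-4-hydroxy-2,6,6-trimethyl-4-(prop-1-yn-1-yl)cyclohex-2-en-1-one
Product: 3 2,6,6-trimethyl-4-(2-oxopropylidene)cyclohex-2-en-1-one (E/Z mixture)
Conditions: Ph3PAuNTf2 (2 mol %), MeOH (1 equiv), toluene, rt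
Reagents that add atoms: none
Why: gold(I)-catalysed Meyer–Schuster rearrangement (1,3-hydroxyl shift of a tertiary propargylic alcohol) should give the conjugated methyl ketone; both alkene isomers converge on the same enolate in step 3.

Step 3
Reactants: 3 2,6,6-trimethyl-4-(2-oxopropylidene)cyclohex-2-en-1-one; 4 triphenyl(vinyl)phosphonium bromide
Product: 6 rac-1,1,3,6-tetramethyl-8,8a-dihydronaphthalen-2(1H)-one, via phosphorus ylide 5 (not isolated)
Conditions: NaH (1.05 equiv), THF–DMSO, 0 °C; then 4, rt → 60 °C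
Reagents that add atoms: none
Why: NaH removes a γ-hydrogen from the only sp3 γ-carbon (the ring CH2 next to CMe2, the future C8a), and the γ-carbon of the extended enolate adds to the vinylphosphonium salt (Michael addition, C8–C8a) to give ylide 5, which attacks the methyl ketone in an intramolecular Wittig reaction (C6–C7, loss of Ph3PO). The closest known reaction type is the Schweizer/Büchi–Wüest annulation of dienolates with vinyltriphenylphosphonium bromide to cyclohexa-1,3-dienes. The ring closes by 6-exo-trig attack of the ylide carbon on the carbonyl group followed by oxaphosphetane collapse. The one new stereocentre, C8a, has no controlling element and forms as a racemate that is resolved in step 5. The step needs γ- rather than α- or ε-attack and the Z enone geometry; adducts that cannot reach the ketone through a six-membered transition state should revert by retro-Michael reaction and enolate equilibration, so only the γ,Z-ylide is drained irreversibly.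

Step 4
Reactants: 6 rac-1,1,3,6-tetramethyl-8,8a-dihydronaphthalen-2(1H)-one
Product: 7 rac-cis-(4aS*,8aS*)-1,1,3,6-tetramethyl-4a,7,8,8a-tetrahydronaphthalen-2(1H)-one
Conditions: (η6-naphthalene)Cr(CO)3 (10 mol %), H2 (4 atm), THF, 40 °C
Reagents that add atoms: none
Why: arene–Cr(CO)3-catalysed 1,4-hydrogenation of the s-cis homoannular diene adds both hydrogens (C4a, C7) from the chromium-bound face, expected to be the face of H-8a opposite the C1 quaternary carbon, so C4a-H is set cis to C8a-H; the s-trans enone and the transoid C3=C4–C4a=C5 unit cannot chelate and should stay.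

Step 5
Reactants: 7 rac-cis-(4aS*,8aS*)-1,1,3,6-tetramethyl-4a,7,8,8a-tetrahydronaphthalen-2(1H)-one
Product: 8 (4aR,8aS)-1,1,3,6-tetramethyl-3,4,4a,7,8,8a-hexahydronaphthalen-2(1H)-one (C3 configuration immaterial)
Conditions: ene-reductase (Old Yellow Enzyme family), NADP+ (cat.), glucose dehydrogenase, D-glucose, phosphate buffer pH 7, 5% DMSO, 30 °C, stopped at about half conversion; chromatography
Reagents that add atoms: none
Why: ene-reductases reduce 2-methylcyclohex-2-enones such as ketoisophorone and sense the stereocentre next to the β-carbon, so this kinetic resolution should convert only (4aS,8aS)-7 and thereby fix the absolute configuration of C4a and C8a (the descriptor change at C4a is a priority effect); unreacted (4aR,8aR)-7 is removed, which limits the step to half of the material.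

Step 6
Reactants: 8 (4aR,8aS)-1,1,3,6-tetramethyl-3,4,4a,7,8,8a-hexahydronaphthalen-2(1H)-one
Product: 9 (4aR,8aS)-1,1,3,6-tetramethyl-1,4,4a,7,8,8a-hexahydronaphthalen-2-yl trifluoromethanesulfonate
Conditions: KHMDS, THF, −78 °C; PhNTf2, −78 → 0 °C
Reagents that add atoms: N-phenylbis(trifluoromethanesulfonimide), O=S(=O)(N(c1ccccc1)S(=O)(=O)C(F)(F)F)C(F)(F)F
Why: enolisation is regiospecific (only C3 carries an α-hydrogen) and O-triflation gives the tetrasubstituted enol triflate, as known for 2,2,6-trimethylcyclohexanone.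

Step 7
Reactants: 10 (S)-2-methylglycidol
Product: 11 [(2R)-2-methyloxiran-2-yl]methyl 4-methylbenzenesulfonate
Conditions: TsCl, Et3N, DMAP (cat.), CH2Cl2, 0 °C
Reagents that add atoms: p-toluenesulfonyl chloride, Cc1ccc(cc1)S(Cl)(=O)=O
Why: sulfonylation of the primary alcohol leaves the quaternary stereocentre untouched (the descriptor changes by priority only).

Step 8
Reactants: 11 [(2R)-2-methyloxiran-2-yl]methyl 4-methylbenzenesulfonate
Product: 13 (2R)-2-(but-3-en-1-yl)-2-methyloxirane, via hydroxy tosylate 12 (not isolated)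
Conditions: allylMgCl, CuI (10 mol %), THF, −40 °C; then K2CO3, MeOH, rt
Reagents that add atoms: allylmagnesium chloride, C=CC[Mg]Cl
Why: copper-catalysed Grignard opening of the glycidyl tosylate at the epoxide CH2 and intramolecular Williamson closure of the tertiary alkoxide onto the tosylate transpose the epoxide without breaking the quaternary C–O bond, so configuration is retained.

Step 9
Reactants: 13 (2R)-2-(but-3-en-1-yl)-2-methyloxirane
Product: 15 3-[(2R)-2-methyloxiran-2-yl]propanal, via secondary ozonide 14 (not isolated)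
Conditions: O3, CH2Cl2, −78 °C; PPh3, −78 °C → rt
Reagents that add atoms: ozone, [O-][O+]=O
Why: ozonolysis with reductive work-up cleaves the terminal alkene to the aldehyde; the epoxide is inert to ozone.

Step 10
Reactants: 15 3-[(2R)-2-methyloxiran-2-yl]propanal; 16 (4R)-4-benzyl-3-propanoyl-1,3-oxazolidin-2-one
Product: 18 (4R)-4-benzyl-3-{(2R,3S)-3-hydroxy-2-methyl-5-[(2R)-2-methyloxiran-2-yl]pentanoyl}-1,3-oxazolidin-2-one, via Z-boron enolate 17 (not isolated)
Conditions: Bu2BOTf, i-Pr2NEt, CH2Cl2, −78 → 0 °C; 15, −78 °C; pH 7 buffer, MeOH, H2O2, 0 °C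
Reagents that add atoms: none
Why: Evans syn-aldol reaction through the Z-boron enolate and a Zimmerman–Traxler transition state; the (R)-auxiliary sets C2′ (R) and C3′ (S) independently of the remote epoxide.

Step 11
Reactants: 18 (4R)-4-benzyl-3-{(2R,3S)-3-hydroxy-2-methyl-5-[(2R)-2-methyloxiran-2-yl]pentanoyl}-1,3-oxazolidin-2-one
Product: 19 (2S,3S)-2-methyl-5-[(2R)-2-methyloxiran-2-yl]pentane-1,3-diol
Conditions: NaBH4, THF–H2O, 0 °C → rt
Reagents that add atoms: none
Why: borohydride reductive cleavage of the N-acyl oxazolidinone gives the primary alcohol and should neither open the epoxide nor epimerise C2′.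

Step 12
Reactants: 19 (2S,3S)-2-methyl-5-[(2R)-2-methyloxiran-2-yl]pentane-1,3-diol
Product: 20 (2S,3S)-1-[(tert-butyldiphenylsilyl)oxy]-2-methyl-5-[(2R)-2-methyloxiran-2-yl]pentan-3-ol
Conditions: TBDPSCl, imidazole, CH2Cl2, 0 °C
Reagents that add atoms: tert-butyl(chloro)diphenylsilane, CC(C)(C)[Si](Cl)(c1ccccc1)c1ccccc1
Why: selective silylation of the primary hydroxyl by the bulky silyl chloride.

Step 13
Reactants: 20 (2S,3S)-1-[(tert-butyldiphenylsilyl)oxy]-2-methyl-5-[(2R)-2-methyloxiran-2-yl]pentan-3-ol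
Product: 21 (2S,3S)-1-[(tert-butyldiphenylsilyl)oxy]-2-methyl-5-[(2R)-2-methyloxiran-2-yl]pentan-3-yl methanesulfonate
Conditions: MsCl, Et3N, CH2Cl2, −20 → 0 °C
Reagents that add atoms: methanesulfonyl chloride, CS(Cl)(=O)=O
Why: mesylation of the secondary alcohol proceeds with retention and prepares C3′ for displacement with inversion.

Step 14
Reactants: 21 (2S,3S)-1-[(tert-butyldiphenylsilyl)oxy]-2-methyl-5-[(2R)-2-methyloxiran-2-yl]pentan-3-yl methanesulfonate
Product: 22 (2S,5S,6S)-7-[(tert-butyldiphenylsilyl)oxy]-2-hydroperoxy-1-hydroxy-2,6-dimethylheptan-5-yl methanesulfonate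
Conditions: anhydrous H2O2 in Et2O, phosphomolybdic acid (cat.), rt
Reagents that add atoms: hydrogen peroxide, OO
Why: phosphomolybdic acid-catalysed perhydrolysis of a 2,2-disubstituted epoxide: H2O2 should attack the tertiary carbon of the activated epoxide from the rear, forming the C6′–OOH centre with inversion and releasing C7′ as CH2OH.

Step 15
Reactants: 22 (2S,5S,6S)-7-[(tert-butyldiphenylsilyl)oxy]-2-hydroperoxy-1-hydroxy-2,6-dimethylheptan-5-yl methanesulfonate
Product: 23 {(3S,6R)-6-[(2S)-1-[(tert-butyldiphenylsilyl)oxy]propan-2-yl]-3-methyl-1,2-dioxan-3-yl}methanol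
Conditions: KOt-Bu (1.0 equiv), 18-crown-6, toluene, 0 °C
Reagents that add atoms: none
Why: intramolecular alkylation of the hydroperoxide anion (6-exo-tet SN2) displaces the secondary mesylate with inversion at C3′, which places the two carbon chains cis on the dioxane and makes C2′/C3′ anti; the more acidic OOH is deprotonated in preference to the primary OH.

Step 16
Reactants: 23 {(3S,6R)-6-[(2S)-1-[(tert-butyldiphenylsilyl)oxy]propan-2-yl]-3-methyl-1,2-dioxan-3-yl}methanol
Product: 24 (3S,6R)-6-[(2S)-1-[(tert-butyldiphenylsilyl)oxy]propan-2-yl]-3-methyl-1,2-dioxane-3-carbaldehyde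
Conditions: Dess–Martin periodinane, NaHCO3, CH2Cl2, 0 °C → rt
Reagents that add atoms: none
Why: Dess–Martin oxidation gives the non-enolisable α-peroxy aldehyde; dialkyl peroxides tolerate hypervalent iodine oxidants.

Step 17
Reactants: 24 (3S,6R)-6-[(2S)-1-[(tert-butyldiphenylsilyl)oxy]propan-2-yl]-3-methyl-1,2-dioxane-3-carbaldehyde
Product: 25 tert-butyl{(2S)-2-[(3R,6S)-6-ethynyl-6-methyl-1,2-dioxan-3-yl]propoxy}diphenylsilane
Conditions: dimethyl (1-diazo-2-oxopropyl)phosphonate, K2CO3, MeOH, 0 °C → rt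
Reagents that add atoms: dimethyl (1-diazo-2-oxopropyl)phosphonate, CC(=O)C(=[N+]=[N-])P(=O)(OC)OC
Why: Seyferth–Gilbert homologation with the Ohira–Bestmann reagent converts the aldehyde into the terminal alkyne (C7′≡C8′) under mild carbonate conditions that should leave the peroxide intact.

Step 18
Reactants: 9 (4aR,8aS)-1,1,3,6-tetramethyl-1,4,4a,7,8,8a-hexahydronaphthalen-2-yl trifluoromethanesulfonate; 25 tert-butyl{(2S)-2-[(3R,6S)-6-ethynyl-6-methyl-1,2-dioxan-3-yl]propoxy}diphenylsilane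
Product: 26 tert-butyl{(2S)-2-[(3R,6S)-6-methyl-6-{[(4aR,8aS)-1,1,3,6-tetramethyl-1,4,4a,7,8,8a-hexahydronaphthalen-2-yl]ethynyl}-1,2-dioxan-3-yl]propoxy}diphenylsilane
Conditions: Pd(PPh3)4 (5 mol %), CuI (10 mol %), i-Pr2NH, THF, rt
Reagents that add atoms: none
Why: Sonogashira coupling of the hindered enol triflate (as for 2,6,6-trimethylcyclohexenyl triflate) with the terminal alkyne forms the C2–C8′ bond; Pd/Cu couplings are tolerated by dialkyl peroxides.

Step 19
Reactants: 26 tert-butyl{(2S)-2-[(3R,6S)-6-methyl-6-{[(4aR,8aS)-1,1,3,6-tetramethyl-1,4,4a,7,8,8a-hexahydronaphthalen-2-yl]ethynyl}-1,2-dioxan-3-yl]propoxy}diphenylsilane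
Product: 28 tert-butyl{(2S)-2-[(3R,6R)-6-methyl-6-{2-[(4aR,8aS)-1,1,3,6-tetramethyl-1,4,4a,7,8,8a-hexahydronaphthalen-2-yl]ethyl}-1,2-dioxan-3-yl]propoxy}diphenylsilane, via Z-alkene 27 (not isolated)
Conditions: 2-nitrobenzenesulfonylhydrazide (excess, in portions), Et3N, CH2Cl2, rt
Reagents that add atoms: none
Why: diimide reduction transfers H2 in a concerted syn fashion to the alkyne and then to the cis-disubstituted alkene, and should spare the tri- and tetrasubstituted ring alkenes and, unlike catalytic hydrogenation, the O–O bond.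

Step 20
Reactants: 28 tert-butyl{(2S)-2-[(3R,6R)-6-methyl-6-{2-[(4aR,8aS)-1,1,3,6-tetramethyl-1,4,4a,7,8,8a-hexahydronaphthalen-2-yl]ethyl}-1,2-dioxan-3-yl]propoxy}diphenylsilane
Product: 29 (2S)-2-[(3R,6R)-6-methyl-6-{2-[(4aR,8aS)-1,1,3,6-tetramethyl-1,4,4a,7,8,8a-hexahydronaphthalen-2-yl]ethyl}-1,2-dioxan-3-yl]propan-1-ol
Conditions: TBAF, AcOH (1:1), THF, rt
Reagents that add atoms: none
Why: fluoride cleavage of the silyl ether; buffering with acetic acid avoids base-induced fragmentation of the peroxide.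

Step 21
Reactants: 29 (2S)-2-[(3R,6R)-6-methyl-6-{2-[(4aR,8aS)-1,1,3,6-tetramethyl-1,4,4a,7,8,8a-hexahydronaphthalen-2-yl]ethyl}-1,2-dioxan-3-yl]propan-1-ol
Product: 31 (2R)-2-[(3R,6R)-6-methyl-6-{2-[(4aR,8aS)-1,1,3,6-tetramethyl-1,4,4a,7,8,8a-hexahydronaphthalen-2-yl]ethyl}-1,2-dioxan-3-yl]propanoic acid, via aldehyde 30 (not isolated)
Conditions: TEMPO (cat.), PhI(OAc)2, MeCN–pH 7 buffer, rt
Reagents that add atoms: water, O
Why: TEMPO/PhI(OAc)2 oxidation in aqueous acetonitrile takes the primary alcohol through the aldehyde and its hydrate to the acid under near-neutral conditions that should not epimerise C2′ or touch the alkenes and the peroxide.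

**Compound list**

1 | ketoisophorone (2,6,6-trimethylcyclohex-2-ene-1,4-dione) | CC1=CC(=O)CC(C)(C)C1=O | starting material
2 | rac-4-hydroxy-2,6,6-trimethyl-4-(prop-1-yn-1-yl)cyclohex-2-en-1-one | CC#CC1(O)C=C(C)C(=O)C(C)(C)C1 | intermediate
3 | 2,6,6-trimethyl-4-(2-oxopropylidene)cyclohex-2-en-1-one (E/Z mixture) | CC(=O)C=C1C=C(C)C(=O)C(C)(C)C1 | intermediate
4 | triphenyl(vinyl)phosphonium bromide | C=C[P+](c1ccccc1)(c1ccccc1)c1ccccc1.[Br-] | starting material
5 | rac-(Z)-2,6,6-trimethyl-4-(2-oxopropylidene)-5-[2-(triphenyl-λ5-phosphanylidene)ethyl]cyclohex-2-en-1-one (acetyl syn to C5) | CC(=O)/C=C1\C(CC=P(c2ccccc2)(c2ccccc2)c2ccccc2)C(C)(C)C(=O)C(C)=C1 | intermediate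
6 | rac-1,1,3,6-tetramethyl-8,8a-dihydronaphthalen-2(1H)-one | CC1=CCC2C(=C1)C=C(C)C(=O)C2(C)C | intermediate
7 | rac-cis-1,1,3,6-tetramethyl-4a,7,8,8a-tetrahydronaphthalen-2(1H)-one (SMILES: (4aS,8aS) enantiomer) | CC1=C[C@H]2C=C(C)C(=O)C(C)(C)[C@H]2CC1 | intermediate
8 | (4aR,8aS)-1,1,3,6-tetramethyl-3,4,4a,7,8,8a-hexahydronaphthalen-2(1H)-one (C3 undefined) | CC1=C[C@H]2CC(C)C(=O)C(C)(C)[C@H]2CC1 | intermediate
9 | (4aR,8aS)-1,1,3,6-tetramethyl-1,4,4a,7,8,8a-hexahydronaphthalen-2-yl trifluoromethanesulfonate | CC1=C[C@H]2CC(C)=C(OS(=O)(=O)C(F)(F)F)C(C)(C)[C@H]2CC1 | intermediate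
10 | (S)-2-methylglycidol | C[C@]1(CO)CO1 | starting material
11 | [(2R)-2-methyloxiran-2-yl]methyl 4-methylbenzenesulfonate | Cc1ccc(cc1)S(=O)(=O)OC[C@@]1(C)CO1 | intermediate
12 | (2R)-2-hydroxy-2-methylhex-5-en-1-yl 4-methylbenzenesulfonate | C=CCC[C@](O)(C)COS(=O)(=O)c1ccc(C)cc1 | intermediate
13 | (2R)-2-(but-3-en-1-yl)-2-methyloxirane | C=CCC[C@]1(C)CO1 | intermediate
14 | 3-{2-[(2R)-2-methyloxiran-2-yl]ethyl}-1,2,4-trioxolane | C1OC(CC[C@]2(C)CO2)OO1 | intermediate
15 | 3-[(2R)-2-methyloxiran-2-yl]propanal | O=CCC[C@]1(C)CO1 | intermediate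
16 | (4R)-4-benzyl-3-propanoyl-1,3-oxazolidin-2-one | CCC(=O)N1[C@H](Cc2ccccc2)COC1=O | starting material
17 | (Z)-dibutylboron enolate of 16 | C/C=C(\OB(CCCC)CCCC)N1[C@H](Cc2ccccc2)COC1=O | intermediate
18 | (4R)-4-benzyl-3-{(2R,3S)-3-hydroxy-2-methyl-5-[(2R)-2-methyloxiran-2-yl]pentanoyl}-1,3-oxazolidin-2-one | C1O[C@]1(C)CC[C@@H]([C@@H](C)C(=O)N1[C@H](Cc2ccccc2)COC1=O)O | intermediate
19 | (2S,3S)-2-methyl-5-[(2R)-2-methyloxiran-2-yl]pentane-1,3-diol | C1O[C@]1(C)CC[C@@H]([C@@H](C)CO)O | intermediate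
20 | (2S,3S)-1-[(tert-butyldiphenylsilyl)oxy]-2-methyl-5-[(2R)-2-methyloxiran-2-yl]pentan-3-ol | C1O[C@]1(C)CC[C@@H]([C@@H](C)CO[Si](c1ccccc1)(c1ccccc1)C(C)(C)C)O | intermediate
21 | (2S,3S)-1-[(tert-butyldiphenylsilyl)oxy]-2-methyl-5-[(2R)-2-methyloxiran-2-yl]pentan-3-yl methanesulfonate | C1O[C@]1(C)CC[C@@H]([C@@H](C)CO[Si](c1ccccc1)(c1ccccc1)C(C)(C)C)OS(C)(=O)=O | intermediate
22 | (2S,5S,6S)-7-[(tert-butyldiphenylsilyl)oxy]-2-hydroperoxy-1-hydroxy-2,6-dimethylheptan-5-yl methanesulfonate | OC[C@@](C)(OO)CC[C@@H]([C@@H](C)CO[Si](c1ccccc1)(c1ccccc1)C(C)(C)C)OS(C)(=O)=O | intermediate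
23 | {(3S,6R)-6-[(2S)-1-[(tert-butyldiphenylsilyl)oxy]propan-2-yl]-3-methyl-1,2-dioxan-3-yl}methanol | OC[C@]1(C)CC[C@H]([C@@H](C)CO[Si](c2ccccc2)(c2ccccc2)C(C)(C)C)OO1 | intermediate
24 | (3S,6R)-6-[(2S)-1-[(tert-butyldiphenylsilyl)oxy]propan-2-yl]-3-methyl-1,2-dioxane-3-carbaldehyde | O=C[C@]1(C)CC[C@H]([C@@H](C)CO[Si](c2ccccc2)(c2ccccc2)C(C)(C)C)OO1 | intermediate
25 | tert-butyl{(2S)-2-[(3R,6S)-6-ethynyl-6-methyl-1,2-dioxan-3-yl]propoxy}diphenylsilane | C#C[C@]1(C)CC[C@H]([C@@H](C)CO[Si](c2ccccc2)(c2ccccc2)C(C)(C)C)OO1 | intermediate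
26 | tert-butyl{(2S)-2-[(3R,6S)-6-methyl-6-{[(4aR,8aS)-1,1,3,6-tetramethyl-1,4,4a,7,8,8a-hexahydronaphthalen-2-yl]ethynyl}-1,2-dioxan-3-yl]propoxy}diphenylsilane | CC1=C[C@H]2CC(C)=C(C#C[C@]3(C)CC[C@H]([C@@H](C)CO[Si](c4ccccc4)(c4ccccc4)C(C)(C)C)OO3)C(C)(C)[C@H]2CC1 | intermediate
27 | tert-butyl{(2S)-2-[(3R,6S)-6-methyl-6-{(Z)-2-[(4aR,8aS)-1,1,3,6-tetramethyl-1,4,4a,7,8,8a-hexahydronaphthalen-2-yl]ethenyl}-1,2-dioxan-3-yl]propoxy}diphenylsilane | CC1=C[C@H]2CC(C)=C(/C=C\[C@]3(C)CC[C@H]([C@@H](C)CO[Si](c4ccccc4)(c4ccccc4)C(C)(C)C)OO3)C(C)(C)[C@H]2CC1 | intermediate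
28 | tert-butyl{(2S)-2-[(3R,6R)-6-methyl-6-{2-[(4aR,8aS)-1,1,3,6-tetramethyl-1,4,4a,7,8,8a-hexahydronaphthalen-2-yl]ethyl}-1,2-dioxan-3-yl]propoxy}diphenylsilane | CC1=C[C@H]2CC(C)=C(CC[C@]3(C)CC[C@H]([C@@H](C)CO[Si](c4ccccc4)(c4ccccc4)C(C)(C)C)OO3)C(C)(C)[C@H]2CC1 | intermediate
29 | (2S)-2-[(3R,6R)-6-methyl-6-{2-[(4aR,8aS)-1,1,3,6-tetramethyl-1,4,4a,7,8,8a-hexahydronaphthalen-2-yl]ethyl}-1,2-dioxan-3-yl]propan-1-ol | CC1=C[C@H]2CC(C)=C(CC[C@]3(C)CC[C@H]([C@@H](C)CO)OO3)C(C)(C)[C@H]2CC1 | intermediate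
30 | (2R)-2-[(3R,6R)-6-methyl-6-{2-[(4aR,8aS)-1,1,3,6-tetramethyl-1,4,4a,7,8,8a-hexahydronaphthalen-2-yl]ethyl}-1,2-dioxan-3-yl]propanal | CC1=C[C@H]2CC(C)=C(CC[C@]3(C)CC[C@H]([C@@H](C)C=O)OO3)C(C)(C)[C@H]2CC1 | intermediate
31 | (2R)-2-[(3R,6R)-6-methyl-6-{2-[(4aR,8aS)-1,1,3,6-tetramethyl-1,4,4a,7,8,8a-hexahydronaphthalen-2-yl]ethyl}-1,2-dioxan-3-yl]propanoic acid (CNP0122760.1) | CC1=C[C@H]2CC(C)=C(CC[C@]3(C)CC[C@H]([C@@H](C)C(=O)O)OO3)C(C)(C)[C@H]2CC1 | target

**Step count and risks**

Total step count: 21. Longest linear sequence: 15 steps (10 → 31, steps 7–21); the core branch (1 → 9) has 6 steps before the union.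

Steps most likely to fail:

Step 3 (key annulation). The extended enolate may be alkylated at its α- or ε-carbon instead of at C8a, or the ylide may be quenched by proton transfer before it closes onto the ketone. The fallback sets out from 1 and gives up the one-pot bond pair. A Robinson annulation of 1 with methyl vinyl ketone (Michael addition of the C5 enolate, then aldol condensation with pyrrolidine/AcOH) should give racemic 1,1,3-trimethyl-8,8a-dihydronaphthalene-2,6(1H,7H)-dione F1. Chemoselective addition of MeLi/CeCl3 to the unhindered dienone carbonyl should give 6-hydroxy-1,1,3,6-tetramethyl-6,7,8,8a-tetrahydronaphthalen-2(1H)-one F2. Dehydration (Burgess reagent or catalytic TsOH) towards the conjugated endocyclic position returns to 6.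

Step 5 (enzymatic resolution). The hindered, gem-dimethyl-flanked carbonyl may bind poorly in the active site, or the enzyme may discriminate the enantiomers of 7 insufficiently. The fallback sets out from 7: the racemate is separated by preparative chromatography on a chiral stationary phase, and (4aS,8aS)-7 is reduced in the 1,4-sense with L-Selectride. The regiospecific enolate is trapped with PhNTf2, which comes back to the route at 9; no new compound is made (F0).

Step 14 (perhydrolysis). Partial ionisation at the tertiary carbon would erode the configuration of C6′, and Lewis-acid-induced rearrangement of the epoxide to an aldehyde may compete. The fallback sets out from 21 and reverses the order of the two C–O bond formations. Intermolecular SN2 displacement of the mesylate by hydroperoxide anion (H2O2, KOH, MeOH, 0 °C, inversion at C3′) should give tert-butyl{[(2S,3R)-3-hydroperoxy-2-methyl-5-[(2R)-2-methyloxiran-2-yl]pentyl]oxy}diphenylsilane F3. Acid-catalysed (camphorsulfonic acid, CH2Cl2) intramolecular 6-exo opening of the epoxide at its tertiary carbon by the OOH group, with inversion, then comes back to the route at 23.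

**Further compounds**

F1 | step 3 | 1,1,3-trimethyl-8,8a-dihydronaphthalene-2,6(1H,7H)-dione (racemate) | CC1=CC2=CC(=O)CCC2C(C)(C)C1=O
F2 | step 3 | 6-hydroxy-1,1,3,6-tetramethyl-6,7,8,8a-tetrahydronaphthalen-2(1H)-one (diastereomer mixture) | CC1=CC2=CC(C)(O)CCC2C(C)(C)C1=O
F0 | step 5 | none | none
F3 | step 14 | tert-butyl{[(2S,3R)-3-hydroperoxy-2-methyl-5-[(2R)-2-methyloxiran-2-yl]pentyl]oxy}diphenylsilane | C1O[C@]1(C)CC[C@H]([C@@H](C)CO[Si](c1ccccc1)(c1ccccc1)C(C)(C)C)OO
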